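**Plan**
- Retrosynthesis: the C11 silyl ether is cut last. Before it come the ring C–ring D biaryl bond, the ring C–allyl bond and the aryl–O bond of the C4 ether, which leaves the eudesmane-4α,11-diol core. In the core, the C2–C3 bond and the C4–OH bond are cut together, leading back to elemol.
- Forward: ring B is the cyclohexane of elemol. Ring A is closed onto it by olefin-assisted solvolysis. Ring C is then attached to the C4 oxygen as a 4-bromo-2-chlorophenyl group and allylated at the bromide, ring D is joined at the chloride, and desilylation ends the route.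
- Enabling feature: elemol is the decalin of the target without the C2–C3 bond and the C4 oxygen. Its C10 vinyl group supplies C1–C2 and its C5 isopropenyl group supplies C3=C4(–C15), a 5-hexenyl array once C2 carries a leaving group.
- Stereochemistry: C5, C7 and C10 are taken unchanged from natural elemol. C4 is set in the ring closure by anti addition across C3=C4 in a chair (oxygen equatorial 4α, methyl axial 4β). No later step breaks a bond to a stereocentre.

Key step: step 4

Assumption: eudesmane numbering is used for the terpene carbons, also in the ring-opened (elemane) compounds, and natural elemol is taken as commercially available.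

Step 1
Reactants: 1 elemol; 2 triethylsilyl trifluoromethanesulfonate
Product: 3 elemol triethylsilyl ether (C11–OSiEt3)
Conditions: Et3SiOTf, 2,6-lutidine, CH2Cl2, −78 to 0 °C
Reagents that add atoms: triethylsilyl trifluoromethanesulfonate, CC[Si](CC)(CC)OS(=O)(=O)C(F)(F)F
Why: Silylation of the hindered tertiary C11 alcohol with a silyl triflate and a hindered pyridine base is standard, touches neither alkene nor any stereocentre, and masks the only hydroxyl so that the C4 alcohol made later can be arylated alone.

Step 2
Reactants: 3 elemol triethylsilyl ether; 4 catecholborane; 5 hydrogen peroxide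
Product: 7 C2 primary alcohol (C10 vinyl converted to CH2CH2OH), via B-alkylcatecholborane 6 (not isolated)
Conditions: catecholborane, RhCl(PPh3)3 (cat.), THF, 20 °C; then NaOH, H2O2, THF/H2O, 0 to 20 °C
Reagents that add atoms: hydrogen peroxide, OO
Why: Rhodium-catalysed hydroboration is far more sensitive to alkene substitution than the uncatalysed reaction, so the monosubstituted C1=C2 vinyl group should react and the hindered 1,1-disubstituted isopropenyl group should not; boron goes to the terminal carbon C2 and alkaline peroxide replaces it by hydroxyl, with no stereocentre created.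

Step 3
Reactants: 7 C2 primary alcohol; 8 4-nitrobenzenesulfonyl chloride
Product: 9 C2 4-nitrobenzenesulfonate (nosylate) of the silylated seco-alcohol
Conditions: 4-O2NC6H4SO2Cl, pyridine, CH2Cl2, 0 °C
Reagents that add atoms: 4-nitrobenzenesulfonyl chloride, O=S(=O)(Cl)c1ccc([N+](=O)[O-])cc1
Why: Sulfonylation of an unhindered primary alcohol in pyridine is routine and gives an arenesulfonate that ionises far more readily than a tosylate, which is what step 4 needs.

Step 4
Reactants: 9 C2 nosylate; 10 water
Product: 12 11-(triethylsilyloxy)eudesman-4α-ol (4β-methyl; 5α-H; 10β-methyl; 7β side chain), via eudesman-4-yl cation 11 (not isolated)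
Conditions: (CF3)2CHOH/H2O (9:1), 2,6-lutidine, 45 °C
Reagents that add atoms: water, O
Why: In this strongly ionising, weakly nucleophilic medium the C2–O bond of the primary sulfonate should break with assistance from the C3=C4 π bond: the terminal carbon C3 attacks C2 from the rear as the sulfonate leaves, giving the tertiary cation 11 at C4, which water captures. The closest known reaction type is the olefin-assisted solvolysis of 5-hexenyl arenesulfonates, the simplest cation–olefin cyclisation. Ring A closes 6-endo with respect to the C3=C4 bond (6-exo-tet at C2) through a chair in which the bonds from C5 and C10 into ring B are equatorial, so the trans ring fusion carried by elemol is kept. C4 is the only new stereocentre: water adds anti to the new C2–C3 bond, which is the equatorial direction on the α face away from the axial C10 methyl, so oxygen becomes 4α and the methyl 4β (axial). The step needs participation to outrun direct displacement by solvent, 6-endo closure to outrun 5-exo closure, and hydration to outrun proton loss. The poor nucleophilicity of hexafluoroisopropanol, the electron-rich 1,1-disubstituted alkene, the tertiary (rather than primary) cation reached through C3 and the excess of water serve these ends, while the lutidine buffer protects the tertiary silyl ether and the new tertiary alcohol from acid.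

Step 5
Reactants: 13 4-bromo-2-chloro-1-iodobenzene; 14 3-chloroperbenzoic acid; 15 4-toluenesulfonic acid monohydrate; 16 1,3,5-trimethoxybenzene
Product: 18 (4-bromo-2-chlorophenyl)(2,4,6-trimethoxyphenyl)iodonium tosylate, via hydroxy(tosyloxy)iodoarene 17 (not isolated)
Conditions: mCPBA, TsOH·H2O, MeCN, 75 °C; then 1,3,5-trimethoxybenzene, 75 to 20 °C
Reagents that add atoms: 4-toluenesulfonic acid monohydrate, Cc1ccc(S(=O)(=O)O)cc1.O; 1,3,5-trimethoxybenzene, COc1cc(OC)cc(OC)c1
Why: One-pot aryl(trimethoxyphenyl)iodonium salt synthesis: the peracid oxidises the iodoarene to the trivalent-iodine species 17, which then substitutes the electron-rich trimethoxybenzene by electrophilic aromatic substitution.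

Step 6
Reactants: 12 11-(triethylsilyloxy)eudesman-4α-ol; 18 iodonium tosylate
Product: 20 4α-(4-bromo-2-chlorophenoxy)-11-(triethylsilyloxy)eudesmane, via sodium alkoxide 19 (not isolated)
Conditions: NaH, toluene, 50 °C; then 18, 20 °C
Reagents that add atoms: (4-bromo-2-chlorophenyl)(2,4,6-trimethoxyphenyl)iodonium tosylate, COc1cc(OC)c([I+]c2ccc(Br)cc2Cl)c(OC)c1.Cc1ccc(S(=O)(=O)[O-])cc1
Why: Metal-free O-arylation of a tertiary alkoxide with a diaryliodonium salt (ligand coupling at trivalent iodine) is established for hindered tertiary alcohols; the electron-poor, ortho-substituted aryl group is transferred in preference to the electron-rich trimethoxyphenyl group, and C4 keeps its configuration because the C4–O bond is never broken.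

Step 7
Reactants: 20 bromo chloro aryl ether; 21 allylboronic acid pinacol ester
Product: 22 4α-(4-allyl-2-chlorophenoxy)-11-(triethylsilyloxy)eudesmane
Conditions: allylB(pin), Pd(PPh3)4 (cat.), CsF, THF, 65 °C
Reagents that add atoms: allylboronic acid pinacol ester, C=CCB1OC(C)(C)C(C)(C)O1
Why: Suzuki–Miyaura allylation under fluoride activation; Pd(PPh3)4 inserts into the C–Br bond para to oxygen and leaves the C–Cl bond for step 10.

Step 8
Reactants: 23 4-hydroxyphenylboronic acid pinacol ester; 24 allyl bromide
Product: 25 4-(allyloxy)phenylboronic acid pinacol ester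
Conditions: allyl bromide, K2CO3, acetone, 56 °C
Reagents that add atoms: allyl bromide, C=CCBr
Why: Williamson O-allylation of a phenol, to which the pinacol boronate is inert.

Step 9
Reactants: 25 4-(allyloxy)phenylboronic acid pinacol ester
Product: 27 3-allyl-4-hydroxyphenylboronic acid pinacol ester, via 6-allylcyclohexadienone 26 (not isolated)
Conditions: N,N-diethylaniline, 190 °C
Reagents that add atoms: none
Why: Aromatic Claisen rearrangement ([3,3] shift to dienone 26, then tautomerisation); with the para position blocked by boron the allyl group can only end up ortho to the hydroxyl.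

Step 10
Reactants: 22 allyl chloro aryl ether; 27 3-allyl-4-hydroxyphenylboronic acid pinacol ester
Product: 28 11-O-triethylsilyl ether of the target
Conditions: Pd(OAc)2 (cat.), SPhos, K3PO4, toluene/H2O, 80 °C
Reagents that add atoms: 3-allyl-4-hydroxyphenylboronic acid pinacol ester, C=CCc1cc(B2OC(C)(C)C(C)(C)O2)ccc1O
Why: Suzuki–Miyaura coupling of an electron-rich ortho-alkoxy aryl chloride, for which Pd(OAc)2 with SPhos is a standard catalyst; free phenol, allyl groups and the tertiary silyl ether should tolerate aqueous K3PO4 at this temperature.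

Step 11
Reactants: 28 11-O-triethylsilyl ether of the target
Product: 29 target, 4α-O-aryl ether of eudesmane-4α,11-diol with honokiol (CNP0219722.1)
Conditions: Bu4NF, THF, 45 °C
Reagents that add atoms: none
Why: Fluoride cleavage of the tertiary triethylsilyl ether under non-acidic conditions, chosen because the tertiary alkyl aryl ether at C4 would ionise in acid; no stereocentre is affected.

**Compound list**
1 | elemol, 2-[(1R,3S,4S)-4-ethenyl-4-methyl-3-(prop-1-en-2-yl)cyclohexyl]propan-2-ol | C=C[C@]1(C)CC[C@@H](C(C)(C)O)C[C@H]1C(C)=C | starting material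
2 | triethylsilyl trifluoromethanesulfonate | CC[Si](CC)(CC)OS(=O)(=O)C(F)(F)F | starting material
3 | elemol triethylsilyl ether (C11–OSiEt3; C5, C7, C10 as in elemol) | C=C[C@]1(C)CC[C@@H](C(C)(C)O[Si](CC)(CC)CC)C[C@H]1C(C)=C | intermediate
4 | catecholborane | B1Oc2ccccc2O1 | starting material
5 | hydrogen peroxide | OO | starting material
6 | B-alkylcatecholborane (boron on C2 of the former vinyl group) | O1c2ccccc2OB1CC[C@]3(C)CC[C@@H](C(C)(C)O[Si](CC)(CC)CC)C[C@H]3C(C)=C | intermediate (not isolated)
7 | C2 primary alcohol: C10 carries CH2CH2OH, C5 isopropenyl, C11–OSiEt3 | OCC[C@]1(C)CC[C@@H](C(C)(C)O[Si](CC)(CC)CC)C[C@H]1C(C)=C | intermediate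
8 | 4-nitrobenzenesulfonyl chloride | O=S(=O)(Cl)c1ccc([N+](=O)[O-])cc1 | starting material
9 | C2 4-nitrobenzenesulfonate of 7 | O=S(=O)(OCC[C@]1(C)CC[C@@H](C(C)(C)O[Si](CC)(CC)CC)C[C@H]1C(C)=C)c1ccc([N+](=O)[O-])cc1 | intermediate
10 | water | O | starting material
11 | 11-(triethylsilyloxy)eudesman-4-yl cation (trans-fused, 10β-methyl) | C[C+]2CCC[C@]3(C)CC[C@@H](C(C)(C)O[Si](CC)(CC)CC)C[C@H]32 | intermediate (not isolated)
12 | 11-(triethylsilyloxy)eudesman-4α-ol (4β-methyl, 5α-H, 7β side chain, 10β-methyl) | O[C@]1(C)CCC[C@]2(C)CC[C@@H](C(C)(C)O[Si](CC)(CC)CC)C[C@H]21 | intermediate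
13 | 4-bromo-2-chloro-1-iodobenzene | Clc1cc(Br)ccc1I | starting material
14 | 3-chloroperbenzoic acid | O=C(OO)c1cccc(Cl)c1 | starting material
15 | 4-toluenesulfonic acid monohydrate | Cc1ccc(S(=O)(=O)O)cc1.O | starting material
16 | 1,3,5-trimethoxybenzene | COc1cc(OC)cc(OC)c1 | starting material
17 | 4-bromo-2-chloro-1-[hydroxy(tosyloxy)iodo]benzene | OI(OS(=O)(=O)c1ccc(C)cc1)c1ccc(Br)cc1Cl | intermediate (not isolated)
18 | (4-bromo-2-chlorophenyl)(2,4,6-trimethoxyphenyl)iodonium tosylate | COc1cc(OC)c([I+]c2ccc(Br)cc2Cl)c(OC)c1.Cc1ccc(S(=O)(=O)[O-])cc1 | intermediate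
19 | sodium 4α-alkoxide of 12 | [Na+].[O-][C@]1(C)CCC[C@]2(C)CC[C@@H](C(C)(C)O[Si](CC)(CC)CC)C[C@H]21 | intermediate (not isolated)
20 | 4α-(4-bromo-2-chlorophenoxy)-11-(triethylsilyloxy)eudesmane | Clc1cc(Br)ccc1O[C@]2(C)CCC[C@]3(C)CC[C@@H](C(C)(C)O[Si](CC)(CC)CC)C[C@H]32 | intermediate
21 | allylboronic acid pinacol ester | C=CCB1OC(C)(C)C(C)(C)O1 | starting material
22 | 4α-(4-allyl-2-chlorophenoxy)-11-(triethylsilyloxy)eudesmane | C=CCc1ccc(O[C@]2(C)CCC[C@]3(C)CC[C@@H](C(C)(C)O[Si](CC)(CC)CC)C[C@H]32)c(Cl)c1 | intermediate
23 | 4-hydroxyphenylboronic acid pinacol ester | Oc1ccc(B2OC(C)(C)C(C)(C)O2)cc1 | starting material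
24 | allyl bromide | C=CCBr | starting material
25 | 4-(allyloxy)phenylboronic acid pinacol ester | C=CCOc1ccc(B2OC(C)(C)C(C)(C)O2)cc1 | intermediate
26 | 6-allyl-4-(pinacolboryl)cyclohexa-2,4-dien-1-one | C=CCC1C=C(B2OC(C)(C)C(C)(C)O2)C=CC1=O | intermediate (not isolated)
27 | 3-allyl-4-hydroxyphenylboronic acid pinacol ester (2-allyl-4-(pinacolboryl)phenol) | C=CCc1cc(B2OC(C)(C)C(C)(C)O2)ccc1O | intermediate
28 | 11-O-triethylsilyl ether of the target (ring C: O at C1, ring D at C2, allyl at C4; ring D: 3-allyl-4-hydroxyphenyl) | C=CCc1ccc(O[C@]2(C)CCC[C@]3(C)CC[C@@H](C(C)(C)O[Si](CC)(CC)CC)C[C@H]32)c(-c2ccc(O)c(CC=C)c2)c1 | intermediate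
29 | CNP0219722.1, 4α-O-(3',5-diallyl-4'-hydroxybiphenyl-2-yl) ether of eudesmane-4α,11-diol | C=CCc1ccc(O[C@]2(C)CCC[C@]3(C)CC[C@@H](C(C)(C)O)C[C@H]32)c(-c2ccc(O)c(CC=C)c2)c1 | target

**Step count**
Total steps: 11. Longest linear sequence: 8 steps (1, 2, 3, 4, 6, 7, 10, 11).

**Steps most likely to fail**

Step 4. Proton loss from the C4 cation (to the 3-ene, the 4(15)-ene or the 4-ene) or a 1,2-hydride shift from C5 may outrun hydration, and direct displacement at C2 by solvent may outrun π-participation. The fallback makes the same C2–C3 bond by enolate alkylation and sets out from nosylate 9. Ozonolysis of the isopropenyl group (O3, CH2Cl2/MeOH, −78 °C; Me2S) should give the methyl ketone nosylate F1. LiN(iPr)2 in THF at −78 to 0 °C removes a methyl proton, and the kinetic enolate closes ring A by (enolendo)-exo-tet displacement to give 11-(triethylsilyloxy)-15-noreudesman-4-one F2. Wittig methylenation (Ph3P=CH2, THF, 60 °C) should give β-eudesmol triethylsilyl ether F3. mCPBA (NaHCO3, CH2Cl2, 0 °C) should attack the exocyclic alkene from the α face, away from the axial C10 methyl, and give the 4α,15-epoxide F4. LiAlH4 (THF, 0 °C) opens the epoxide at C15, and the route is rejoined at compound 12.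

Step 6. Ligand coupling at the crowded tertiary alkoxide may be slower than base-induced decomposition of the iodonium salt (aryne formation or attack at the trimethoxyphenyl group). The fallback uses nucleophilic aromatic substitution on a formyl-activated fluoroarene and sets out from alcohol 12. Its potassium alkoxide (KN(SiMe3)2, THF/DMF, 0 °C), formed first, should displace fluoride from 3-chloro-4-fluorobenzaldehyde to give the 3-chloro-4-(eudesman-4α-yloxy)benzaldehyde F5. Addition of CH2=CHMgBr (THF, −78 °C) gives the 1-arylprop-2-en-1-ol F6 (either carbinol epimer serves), and ClCO2Me with pyridine gives the methyl carbonate F7. Palladium-catalysed formate hydrogenolysis (Pd(OAc)2, PBu3, HCO2NH4, dioxane, 80 °C) delivers hydride to the benzylic terminus of the allyl complex and should give the allylarene, so the route is rejoined at compound 22.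

Step 2. The catalyst may not discriminate well enough between the two terminal alkenes, so that the isopropenyl group is hydroborated as well, or the hindered vinyl group may react too slowly. The fallback uses oxidation instead of hydroboration and sets out from silyl ether 3. Aldehyde-selective Wacker oxidation (PdCl2(PhCN)2, CuCl2, AgNO2, O2, t-BuOH/MeNO2, 20 °C) acts on monosubstituted alkenes and leaves 1,1-disubstituted ones alone, and should give the C2 aldehyde F8. Reduction with NaBH4 (MeOH, 0 °C), done without delay so that the aldehyde does not undergo an ene reaction with the isopropenyl group, rejoins the route at compound 7.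

Further compounds
F1 | step 4 | C2 4-nitrobenzenesulfonate with the C5 isopropenyl group cleaved to acetyl (methyl ketone nosylate) | O=S(=O)(OCC[C@]1(C)CC[C@@H](C(C)(C)O[Si](CC)(CC)CC)C[C@H]1C(C)=O)c1ccc([N+](=O)[O-])cc1
F2 | step 4 | 11-(triethylsilyloxy)-15-noreudesman-4-one (trans-fused) | O=C1CCC[C@]2(C)CC[C@@H](C(C)(C)O[Si](CC)(CC)CC)C[C@H]21
F3 | step 4 | β-eudesmol triethylsilyl ether (4(15)-ene) | C=C1CCC[C@]2(C)CC[C@@H](C(C)(C)O[Si](CC)(CC)CC)C[C@H]21
F4 | step 4 | 4α,15-epoxy-11-(triethylsilyloxy)eudesmane (oxygen α, CH2 β) | C1O[C@@]12CCC[C@]3(C)CC[C@@H](C(C)(C)O[Si](CC)(CC)CC)C[C@H]32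
F5 | step 6 | 3-chloro-4-[11-(triethylsilyloxy)eudesman-4α-yloxy]benzaldehyde | O=Cc1ccc(O[C@]2(C)CCC[C@]3(C)CC[C@@H](C(C)(C)O[Si](CC)(CC)CC)C[C@H]32)c(Cl)c1
F6 | step 6 | 1-{3-chloro-4-[11-(triethylsilyloxy)eudesman-4α-yloxy]phenyl}prop-2-en-1-ol (carbinol epimers) | C=CC(O)c1ccc(O[C@]2(C)CCC[C@]3(C)CC[C@@H](C(C)(C)O[Si](CC)(CC)CC)C[C@H]32)c(Cl)c1
F7 | step 6 | methyl carbonate of F6 | C=CC(OC(=O)OC)c1ccc(O[C@]2(C)CCC[C@]3(C)CC[C@@H](C(C)(C)O[Si](CC)(CC)CC)C[C@H]32)c(Cl)c1
F8 | step 2 | C2 aldehyde: C10 carries CH2CHO, C5 isopropenyl, C11–OSiEt3 | O=CC[C@]1(C)CC[C@@H](C(C)(C)O[Si](CC)(CC)CC)C[C@H]1C(C)=C
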